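**Plan**

- Ring numbering in the text: cyclohexenone C1 (C=O), C2 (bears the propanoic acid), C3 (bears the trimethylcyclohexane ring through its quaternary carbon C1′), C4, C5, C6 (bears CH2OCHO).
- Retrosynthesis: the formate and the C6–CH2O bond are cut first (C6 is epimerisable and its CH2O group β-eliminable, so it cannot pass through a base-mediated ring closure). The cyclohexenone is then cut at C4–C5 and C2=C3 into methyl ketone 6 and vinyl ketone 13. Ketone 6 goes back to isophorone (C1′–acetyl carbon bond), and 13 to a 3-hydroxy-2-methylpropanoate (acyl–CH2 bond).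
- Feature that permits the annulation: C3 carries the quaternary C1′, so the acetyl group of 6 can enolise only at CH3. Its CH3 (→C4) and C=O (→C3) stand 1,5 to the ring carbonyl and match the acceptor carbon (C5) and donor carbon (C2) of the four-carbon enone unit C5–C6–C1–C2.
- Forward: the cyclohexane ring comes from isophorone (conjugate addition, deoxygenation, ozonolysis); a Michael/aldol annulation then builds the cyclohexenone; tert-butyl ester, hydroxymethylation at C6, formate and acid release follow.
- Stereochemistry: C1′ from a ligand-controlled conjugate addition; the acid α-carbon from methyl (R)-3-hydroxy-2-methylpropanoate (chiral pool); C6 from a ligand-controlled hydroxymethylation.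

Key step: step 7

Remark: the sense of induction in the two ligand-controlled steps (1 and 10) is secured by the choice of ligand enantiomer, both enantiomers being accessible; the descriptors written are those the target requires.

**Step 1**
Reactants: 1 isophorone (3,5,5-trimethylcyclohex-2-en-1-one)
Product: 2 (3R)-3,5,5-trimethyl-3-(prop-1-en-2-yl)cyclohexan-1-one
Conditions: CH2=C(CH3)AlMe2 (from 2-bromopropene, t-BuLi, Et2O, −78 °C, then Me2AlCl), Cu(O2CC4H3S) (10 mol %), chiral phosphinamine ligand Ph2PN[CH(CH3)(2-naphthyl)]2 (11 mol %), Et2O, −30 °C → rt; aq. HCl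
Reagents that add atoms: dimethyl(prop-1-en-2-yl)aluminium, C=C(C)[Al](C)C
Why: Copper-catalysed asymmetric conjugate addition of an alkenylaluminium reagent to a β-substituted cyclic enone (the alkenyl group transfers in preference to methyl); the chiral phosphinamine–copper complex selects the enantiotopic face of the β-carbon and should set the quaternary centre as (R).

**Step 2**
Reactants: 2 (3R)-3,5,5-trimethyl-3-(prop-1-en-2-yl)cyclohexan-1-one
Product: 4 (1S)-1,3,3-trimethyl-1-(prop-1-en-2-yl)cyclohexane, via ketone hydrazone 3 (not isolated)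
Conditions: N2H4·H2O, KOH, diethylene glycol, 130 → 200 °C
Reagents that add atoms: none
Why: Wolff–Kishner reduction (Huang–Minlon procedure) removes the ring carbonyl through the hydrazone; the quaternary centre has no acidic neighbour and the isopropenyl group cannot isomerise, the descriptor changing from R to S only through the change in substituent priorities.

**Step 3**
Reactants: 4 (1S)-1,3,3-trimethyl-1-(prop-1-en-2-yl)cyclohexane
Product: 6 1-[(1S)-1,3,3-trimethylcyclohexyl]ethan-1-one, via ozonide 5 (not isolated)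
Conditions: O3, CH2Cl2, −78 °C; then Me2S, −78 °C → rt
Reagents that add atoms: ozone, [O-][O+]=O
Why: Ozonolysis of the 1,1-disubstituted alkene with reductive work-up releases the methylene carbon as formaldehyde and leaves the methyl ketone, no other oxidisable group being present.

**Step 4**
Reactants: 6 1-[(1S)-1,3,3-trimethylcyclohexyl]ethan-1-one
Product: 8 trimethyl({1-[(1S)-1,3,3-trimethylcyclohexyl]ethenyl}oxy)silane, via lithium enolate 7 (not isolated)
Conditions: LiN(iPr)2, THF, −78 °C; Me3SiCl, −78 °C → rt; pentane, filtration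
Reagents that add atoms: chlorotrimethylsilane, C[Si](C)(C)Cl
Why: Deprotonation of a methyl ketone whose other α-carbon is quaternary can give only one enolate, which is O-silylated (silyl enol ether formation).

**Step 5**
Reactants: 9 methyl (2R)-3-hydroxy-2-methylpropanoate
Product: 10 methyl (2S)-3-iodo-2-methylpropanoate
Conditions: I2, PPh3, imidazole, CH2Cl2, 0 °C → rt
Reagents that add atoms: iodine, II
Why: Appel-type iodination of the primary alcohol (iodide displaces the alkoxyphosphonium group at CH2); the stereocentre is not involved and its descriptor changes from R to S only by priority.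

**Step 6**
Reactants: 10 methyl (2S)-3-iodo-2-methylpropanoate
Product: 13 methyl (2R)-2-methyl-4-oxohex-5-enoate, via alkylzinc iodide 11 (not isolated), via chloro ketone 12 (not isolated)
Conditions: Zn dust, LiCl, THF, 25 °C; then ClCH2CH2COCl, Pd(PPh3)4 (5 mol %), THF, 0 °C → rt; then Et3N, CH2Cl2, 0 °C
Reagents that add atoms: 3-chloropropanoyl chloride, O=C(Cl)CCCl
Why: Zinc insertion gives the configurationally secure β-zincio ester, palladium-catalysed acylation (Negishi-type ketone synthesis) gives the β-chloro ketone, and E1cB loss of HCl with Et3N unmasks the vinyl ketone without touching the ester α-centre.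

**Step 7**
Reactants: 8 trimethyl({1-[(1S)-1,3,3-trimethylcyclohexyl]ethenyl}oxy)silane; 13 methyl (2R)-2-methyl-4-oxohex-5-enoate
Product: 16 (2R)-2-{6-oxo-2-[(1S)-1,3,3-trimethylcyclohexyl]cyclohex-1-en-1-yl}propanoic acid, via diketo ester 14 (not isolated), via diketo carboxylate potassium salt 15 (not isolated)
Conditions: TiCl4, Ti(OiPr)4, CH2Cl2, −78 °C; then MeOH, aq. KOH, 0 → 20 °C, then 65 °C; aq. HCl to pH 3
Reagents that add atoms: potassium hydroxide, [K+].[OH-]
Why: The silyl enol ether 8, whose only nucleophilic carbon is the former acetyl methyl group because the other α-carbon is the quaternary ring carbon, adds in a Lewis-acid-mediated Mukaiyama–Michael reaction to the unsubstituted vinyl terminus of 13 and so forms the C4–C5 bond. Aqueous KOH then saponifies the methyl ester, the enolate of the methylene that becomes C2 adds to the tert-alkyl ketone, and the ketol loses water by E1cB elimination to give the C2=C3 bond; the closest known reaction type is the Robinson annulation in its Mukaiyama–Michael/aldol-condensation form. The six-membered ring closes by a 6-(enolendo)-exo-trig aldol addition, the other enolates of the 1,5-diketone being able to form only four-membered rings, so a single constitution can result. No new stereocentre is formed: the quaternary carbon has no hydrogen, and the carboxylate generated at room temperature before heating protects its α-hydrogen from exchange, so both centres should pass through the hot base unchanged. The selectivities needed are conjugate addition over carbonyl addition and over polymerisation of the vinyl ketone (secured by the TiCl4/Ti(OiPr)4 couple at −78 °C) and aldol condensation over retro-Michael cleavage (secured by the irreversible dehydration to the conjugated tetrasubstituted enone).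

**Step 8**
Reactants: 16 (2R)-2-{6-oxo-2-[(1S)-1,3,3-trimethylcyclohexyl]cyclohex-1-en-1-yl}propanoic acid
Product: 17 tert-butyl (2R)-2-{6-oxo-2-[(1S)-1,3,3-trimethylcyclohexyl]cyclohex-1-en-1-yl}propanoate
Conditions: Cl3CC(=NH)O-t-Bu, BF3·OEt2 (cat.), CH2Cl2/cyclohexane, rt
Reagents that add atoms: tert-butyl 2,2,2-trichloroacetimidate, CC(C)(C)OC(=N)C(Cl)(Cl)Cl
Why: Acid-catalysed O-alkylation of the carboxylic acid by the trichloroacetimidate (tert-butyl cation transfer) runs without base, so neither stereocentre is exposed to enolisation.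

**Step 9**
Reactants: 17 tert-butyl (2R)-2-{6-oxo-2-[(1S)-1,3,3-trimethylcyclohexyl]cyclohex-1-en-1-yl}propanoate
Product: 19 tert-butyl (2R)-2-{6-[(trimethylsilyl)oxy]-2-[(1S)-1,3,3-trimethylcyclohexyl]cyclohexa-1,5-dien-1-yl}propanoate, via lithium dienolate 18 (not isolated)
Conditions: LiN(iPr)2 (1.05 equiv), THF, −78 °C; Me3SiCl, −78 °C → 0 °C; pentane, filtration
Reagents that add atoms: chlorotrimethylsilane, C[Si](C)(C)Cl
Why: Kinetic deprotonation of a cyclohex-2-enone by a lithium amide occurs at the α′-methylene (C6) and not at the γ-position or at the hindered tertiary ester α-hydrogen, which allylic strain holds in the enone plane; O-silylation gives the cross-conjugated 2-silyloxy-1,3-diene.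

**Step 10**
Reactants: 19 tert-butyl (2R)-2-{6-[(trimethylsilyl)oxy]-2-[(1S)-1,3,3-trimethylcyclohexyl]cyclohexa-1,5-dien-1-yl}propanoate
Product: 20 tert-butyl (2R)-2-{(5S)-5-(hydroxymethyl)-6-oxo-2-[(1S)-1,3,3-trimethylcyclohexyl]cyclohex-1-en-1-yl}propanoate
Conditions: aq. HCHO, Sc(OTf)3 (10 mol %), chiral 6,6′-bis(1-hydroxy-2,2-dimethylpropyl)-2,2′-bipyridine (12 mol %), DME/H2O, −20 °C
Reagents that add atoms: formaldehyde, C=O
Why: Lewis-acid-catalysed Mukaiyama aldol reaction with aqueous formaldehyde (catalytic asymmetric hydroxymethylation of a silyl enol ether) at the enol ether carbon C6; the chiral scandium–bipyridine complex chooses the face (catalyst control, the resident stereocentres being remote) and should set this carbon, locant 5 in the name, as (S).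

**Step 11**
Reactants: 20 tert-butyl (2R)-2-{(5S)-5-(hydroxymethyl)-6-oxo-2-[(1S)-1,3,3-trimethylcyclohexyl]cyclohex-1-en-1-yl}propanoate
Product: 21 tert-butyl (2R)-2-{(5S)-5-[(formyloxy)methyl]-6-oxo-2-[(1S)-1,3,3-trimethylcyclohexyl]cyclohex-1-en-1-yl}propanoate
Conditions: HCO2Ac (preformed acetic formic anhydride), pyridine, CH2Cl2, −20 → 0 °C
Reagents that add atoms: acetic formic anhydride, CC(=O)OC=O
Why: O-Formylation of the primary alcohol by the mixed anhydride (formyl transfer is faster than acetyl transfer) under cold, weakly basic conditions that should avoid β-elimination of the β-acyloxy ketone and epimerisation at C6.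

**Step 12**
Reactants: 21 tert-butyl (2R)-2-{(5S)-5-[(formyloxy)methyl]-6-oxo-2-[(1S)-1,3,3-trimethylcyclohexyl]cyclohex-1-en-1-yl}propanoate
Product: 22 (2R)-2-{(5S)-5-[(formyloxy)methyl]-6-oxo-2-[(1S)-1,3,3-trimethylcyclohexyl]cyclohex-1-en-1-yl}propanoic acid
Conditions: HCO2H (neat), 20 °C
Reagents that add atoms: none
Why: Acidolysis of the tert-butyl ester (alkyl–oxygen cleavage through the tert-butyl cation) in formic acid, which cannot exchange the formate for another acyl group and is a weak enough acid to leave the C6 centre unenolised, frees the carboxylic acid.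

**Compound list**

1 | isophorone (3,5,5-trimethylcyclohex-2-en-1-one) | CC1=CC(=O)CC(C)(C)C1 | starting material
2 | (3R)-3,5,5-trimethyl-3-(prop-1-en-2-yl)cyclohexan-1-one | CC(=C)[C@@]1(C)CC(=O)CC(C)(C)C1 | intermediate
3 | (3R)-3,5,5-trimethyl-3-(prop-1-en-2-yl)cyclohexan-1-one hydrazone (C=N geometry not defined) | CC(=C)[C@@]1(C)CC(=NN)CC(C)(C)C1 | intermediate
4 | (1S)-1,3,3-trimethyl-1-(prop-1-en-2-yl)cyclohexane | CC(=C)[C@@]1(C)CCCC(C)(C)C1 | intermediate
5 | 3-methyl-3-[(1S)-1,3,3-trimethylcyclohexyl]-1,2,4-trioxolane (both epimers at the trioxolane carbon) | CC2(OCOO2)[C@@]1(C)CCCC(C)(C)C1 | intermediate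
6 | 1-[(1S)-1,3,3-trimethylcyclohexyl]ethan-1-one | CC(=O)[C@@]1(C)CCCC(C)(C)C1 | intermediate
7 | lithium 1-[(1S)-1,3,3-trimethylcyclohexyl]ethen-1-olate | [Li]OC(=C)[C@@]1(C)CCCC(C)(C)C1 | intermediate
8 | trimethyl({1-[(1S)-1,3,3-trimethylcyclohexyl]ethenyl}oxy)silane | C=C(O[Si](C)(C)C)[C@@]1(C)CCCC(C)(C)C1 | intermediate
9 | methyl (2R)-3-hydroxy-2-methylpropanoate | C[C@@H](C(=O)OC)CO | starting material
10 | methyl (2S)-3-iodo-2-methylpropanoate | C[C@@H](C(=O)OC)CI | intermediate
11 | iodo[(2S)-3-methoxy-2-methyl-3-oxopropyl]zinc | C[C@@H](C(=O)OC)C[Zn]I | intermediate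
12 | methyl (2R)-6-chloro-2-methyl-4-oxohexanoate | C[C@@H](C(=O)OC)CC(=O)CCCl | intermediate
13 | methyl (2R)-2-methyl-4-oxohex-5-enoate | C[C@@H](C(=O)OC)CC(=O)C=C | intermediate
14 | methyl (2R)-2-methyl-4,8-dioxo-8-[(1S)-1,3,3-trimethylcyclohexyl]octanoate | C[C@@H](C(=O)OC)CC(=O)CCCC(=O)[C@@]1(C)CCCC(C)(C)C1 | intermediate
15 | potassium (2R)-2-methyl-4,8-dioxo-8-[(1S)-1,3,3-trimethylcyclohexyl]octanoate | C[C@@H](C(=O)[O-])CC(=O)CCCC(=O)[C@@]1(C)CCCC(C)(C)C1.[K+] | intermediate
16 | (2R)-2-{6-oxo-2-[(1S)-1,3,3-trimethylcyclohexyl]cyclohex-1-en-1-yl}propanoic acid | C[C@@H](C(=O)O)C1=C([C@@]2(C)CCCC(C)(C)C2)CCCC1=O | intermediate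
17 | tert-butyl (2R)-2-{6-oxo-2-[(1S)-1,3,3-trimethylcyclohexyl]cyclohex-1-en-1-yl}propanoate | C[C@@H](C(=O)OC(C)(C)C)C1=C([C@@]2(C)CCCC(C)(C)C2)CCCC1=O | intermediate
18 | lithium 6-[(2R)-1-tert-butoxy-1-oxopropan-2-yl]-5-[(1S)-1,3,3-trimethylcyclohexyl]cyclohexa-1,5-dien-1-olate | C[C@@H](C(=O)OC(C)(C)C)C1=C([C@@]2(C)CCCC(C)(C)C2)CCC=C1O[Li] | intermediate
19 | tert-butyl (2R)-2-{6-[(trimethylsilyl)oxy]-2-[(1S)-1,3,3-trimethylcyclohexyl]cyclohexa-1,5-dien-1-yl}propanoate | C[C@@H](C(=O)OC(C)(C)C)C1=C([C@@]2(C)CCCC(C)(C)C2)CCC=C1O[Si](C)(C)C | intermediate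
20 | tert-butyl (2R)-2-{(5S)-5-(hydroxymethyl)-6-oxo-2-[(1S)-1,3,3-trimethylcyclohexyl]cyclohex-1-en-1-yl}propanoate | C[C@@H](C(=O)OC(C)(C)C)C1=C([C@@]2(C)CCCC(C)(C)C2)CC[C@@H](CO)C1=O | intermediate
21 | tert-butyl (2R)-2-{(5S)-5-[(formyloxy)methyl]-6-oxo-2-[(1S)-1,3,3-trimethylcyclohexyl]cyclohex-1-en-1-yl}propanoate | C[C@@H](C(=O)OC(C)(C)C)C1=C([C@@]2(C)CCCC(C)(C)C2)CC[C@@H](COC=O)C1=O | intermediate
22 | (2R)-2-{(5S)-5-[(formyloxy)methyl]-6-oxo-2-[(1S)-1,3,3-trimethylcyclohexyl]cyclohex-1-en-1-yl}propanoic acid | C[C@@H](C(=O)O)C1=C([C@@]2(C)CCCC(C)(C)C2)CC[C@@H](COC=O)C1=O | target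

**Step count**

Total steps: 12. Longest linear sequence: 10 (steps 1–4 and 7–12, from isophorone); the branch from 9 has 8.

**Steps most likely to fail, with fallbacks**

Step 7. The aldol closure joins a secondary, branched enolate carbon to a neopentyl-type ketone; it may stall at the open diketone or revert by retro-Michael cleavage before dehydration. The fallback closes the ring without the C2 substituent and attaches the propanoic acid afterwards. It sets out from 8. Mukaiyama–Michael addition to but-3-en-2-one (TiCl4, Ti(OiPr)4) should give 1-[(1S)-1,3,3-trimethylcyclohexyl]hexane-1,5-dione F1, which aqueous KOH/MeOH should cyclise to 3-[(1S)-1,3,3-trimethylcyclohexyl]cyclohex-2-en-1-one F2 (the same ketone, but attacked by an unsubstituted methyl-derived enolate). α-Iodination (I2, pyridine, CH2Cl2) should give 2-iodo-3-[(1S)-1,3,3-trimethylcyclohexyl]cyclohex-2-en-1-one F3. Stille coupling with tert-butyl 2-(tributylstannyl)prop-2-enoate (Pd2(dba)3, AsPh3, CuI, DMF) should give tert-butyl 2-{6-oxo-2-[(1S)-1,3,3-trimethylcyclohexyl]cyclohex-1-en-1-yl}prop-2-enoate F4. Acidolysis (CF3CO2H, CH2Cl2) should give 2-{6-oxo-2-[(1S)-1,3,3-trimethylcyclohexyl]cyclohex-1-en-1-yl}prop-2-enoic acid F5. Asymmetric hydrogenation of the acrylic acid with Ru(OAc)2[(R)-BINAP] (H2, MeOH), which leaves the tetrasubstituted enone alone, should set the (R)-centre and return to the route at 16.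

Step 1. Axial delivery of a branched alkenyl group to the β-carbon of isophorone, syn to an axial 5-methyl group, may be slow or poorly face-selective. The fallback replaces asymmetric catalysis by racemic addition and enantiomer separation. It sets out from 1. Copper-catalysed addition of CH2=C(CH3)MgBr (CuBr·SMe2 cat., Me3SiCl, THF, −40 °C) should give racemic 3,5,5-trimethyl-3-(prop-1-en-2-yl)cyclohexan-1-one F6. Its enantiomers are separated by preparative chromatography on a chiral stationary phase, and the (R)-enantiomer is compound 2, where the route is rejoined.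

Step 10. The catalyst may discriminate poorly between the faces of the cyclic, cross-conjugated dienol ether, or hydrolysis of the silyl ether may outrun the aldol reaction. The fallback gives up catalyst control for separation of epimers. It sets out from 19. Hydroxymethylation without a chiral ligand (Yb(OTf)3, aq. HCHO, THF, rt) should give 20 together with tert-butyl (2R)-2-{(5R)-5-(hydroxymethyl)-6-oxo-2-[(1S)-1,3,3-trimethylcyclohexyl]cyclohex-1-en-1-yl}propanoate F7. The two diastereomers are separated by chromatography, F7 is discarded, and the route continues from 20.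

**Further compounds**

F1 | step 7 | 1-[(1S)-1,3,3-trimethylcyclohexyl]hexane-1,5-dione | CC(=O)CCCC(=O)[C@@]1(C)CCCC(C)(C)C1
F2 | step 7 | 3-[(1S)-1,3,3-trimethylcyclohexyl]cyclohex-2-en-1-one | O=C1C=C([C@@]2(C)CCCC(C)(C)C2)CCC1
F3 | step 7 | 2-iodo-3-[(1S)-1,3,3-trimethylcyclohexyl]cyclohex-2-en-1-one | O=C1C(I)=C([C@@]2(C)CCCC(C)(C)C2)CCC1
F4 | step 7 | tert-butyl 2-{6-oxo-2-[(1S)-1,3,3-trimethylcyclohexyl]cyclohex-1-en-1-yl}prop-2-enoate | C=C(C(=O)OC(C)(C)C)C1=C([C@@]2(C)CCCC(C)(C)C2)CCCC1=O
F5 | step 7 | 2-{6-oxo-2-[(1S)-1,3,3-trimethylcyclohexyl]cyclohex-1-en-1-yl}prop-2-enoic acid | C=C(C(=O)O)C1=C([C@@]2(C)CCCC(C)(C)C2)CCCC1=O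
F6 | step 1 | racemic 3,5,5-trimethyl-3-(prop-1-en-2-yl)cyclohexan-1-one | CC(=C)C1(C)CC(=O)CC(C)(C)C1
F7 | step 10 | tert-butyl (2R)-2-{(5R)-5-(hydroxymethyl)-6-oxo-2-[(1S)-1,3,3-trimethylcyclohexyl]cyclohex-1-en-1-yl}propanoate | C[C@@H](C(=O)OC(C)(C)C)C1=C([C@@]2(C)CCCC(C)(C)C2)CC[C@H](CO)C1=O
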